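**Retrosynthetic overview**
- Target 16 is traced back, through detosylation, allyl-for-bromine exchange and C9–O ether formation with eugenol, to bromo alcohol 12 and from there to ester 11.
- The strategy rests on the O1–C2–C3–C3a–C7a dihydrofuran ring, which carries the aryl group on C2 and a single exocyclic carbon (C9) on C3. It is a 2-arylchroman-4-one ring (O1–C2–C3–C4–C4a–C8a) with C4 pushed out of the ring, so C3–C3a is made by a 1,2-shift of the ring-A carbon from C4 to C3 (11 from 8).
- (S)-Flavanone 8 comes from enantioselective conjugate arylation of chromone 4 with boronic acid 7; 4 is made from acetophenone 1 and 7 from boronate phenol 5.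
- Ring order: rings A and B are bought; the pyranone ring is closed in step 2 and contracted to the dihydrofuran ring in step 6.

Key step: step 6

Assumption: the facial sense of the t-BuPyOx/divalent-palladium arylation of chromone 4 is taken to follow that on cyclic enones, so the (R)-ligand is drawn for 2S; if the sense proves opposite on 8, the (S)-ligand is used with no other change.

**Route**

Step 1
Reactants: 1 2-hydroxy-3-methoxyacetophenone
Product: 2 1-(5-bromo-2-hydroxy-3-methoxyphenyl)ethanone
Conditions: NBS (1.05 equiv), MeCN, 0 °C to rt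
Reagents that add atoms: N-bromosuccinimide, O=C1CCC(=O)N1Br
Why: Electrophilic aromatic bromination; the only free position para to the phenol OH (and meta to the acetyl group) is C5, so a single ring bromide should form.

Step 2
Reactants: 2 1-(5-bromo-2-hydroxy-3-methoxyphenyl)ethanone
Product: 4 6-bromo-8-methoxy-4H-chromen-4-one, via enaminone 3 (not isolated)
Conditions: Me2NCH(OMe)2, toluene, 100 °C; then conc. HCl, CH2Cl2, 40 °C
Reagents that add atoms: N,N-dimethylformamide dimethyl acetal, COC(OC)N(C)C
Why: Enaminone chromone synthesis; the methyl ketone condenses with the formamide acetal and acid then drives conjugate addition of the phenol with loss of dimethylamine, closing the pyranone ring.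

Step 3
Reactants: 5 2-methoxy-4-(4,4,5,5-tetramethyl-1,3,2-dioxaborolan-2-yl)phenol
Product: 6 2-methoxy-4-(4,4,5,5-tetramethyl-1,3,2-dioxaborolan-2-yl)phenyl 4-methylbenzenesulfonate
Conditions: TsCl, Et3N, DMAP (cat.), CH2Cl2, 0 °C to rt
Reagents that add atoms: 4-toluenesulfonyl chloride, Cc1ccc(cc1)S(=O)(=O)Cl
Why: O-Sulfonylation of a phenol; the pinacol boronate is inert to these conditions.

Step 4
Reactants: 6 2-methoxy-4-(4,4,5,5-tetramethyl-1,3,2-dioxaborolan-2-yl)phenyl 4-methylbenzenesulfonate
Product: 7 [3-methoxy-4-(tosyloxy)phenyl]boronic acid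
Conditions: NaIO4, NH4OAc, acetone/H2O, rt
Reagents that add atoms: water, O
Why: Oxidative pinacol cleavage; periodate destroys the diol released in the hydrolysis equilibrium and so pulls the boronate ester over to the free boronic acid, which the next step requires.

Step 5
Reactants: 4 6-bromo-8-methoxy-4H-chromen-4-one; 7 [3-methoxy-4-(tosyloxy)phenyl]boronic acid (2 equiv)
Product: 8 (S)-6-bromo-8-methoxy-2-[3-methoxy-4-(tosyloxy)phenyl]chroman-4-one
Conditions: Pd(OCOCF3)2 (5 mol%), (R)-t-BuPyOx (6 mol%), NH4PF6 (30 mol%), H2O (5 equiv), ClCH2CH2Cl, 60 °C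
Reagents that add atoms: none
Why: Catalytic asymmetric conjugate addition of an arylboronic acid to a chromone; the cationic divalent-palladium pyridine-oxazoline complex transfers the aryl group to C2 on the face selected by the tert-butyl group (setting 2S), the C-bound enolate is protonated by water, and because the cycle never passes through zerovalent palladium the aryl bromide and aryl tosylate should be left alone.

Step 6
Reactants: 8 (S)-6-bromo-8-methoxy-2-[3-methoxy-4-(tosyloxy)phenyl]chroman-4-one
Product: 11 methyl (2S,3S)-5-bromo-7-methoxy-2-[3-methoxy-4-(tosyloxy)phenyl]-2,3-dihydrobenzofuran-3-carboxylate (trans), via enol ether 9 (not isolated), via iodanyl ketal 10 (not isolated)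
Conditions: HC(OMe)3, conc. H2SO4 (cat.), rt; then PhI(OAc)2 (1.2 equiv), 0 °C to rt
Reagents that add atoms: trimethyl orthoformate, COC(OC)OC
Why: Acid and orthoformate turn ketone 8 into its dimethyl ketal and then enol ether 9, whose C3 attacks the electrophilic trivalent iodine of PhI(OAc)2 on the face opposite the C2 aryl group while methanol caps C4, giving the trans iodanyl ketal 10 (iodine ligand drawn as acetate). In the diequatorial half-chair of 10 the C4–C4a bond lies anti-periplanar to the C3–iodine bond, so the ring-A carbon C4a shifts from C4 to C3 through a phenonium-like bridged state as iodobenzene leaves, and the dimethoxycarbenium ion at the extruded carbon collapses to the methyl ester. The closest known reaction is the trivalent-iodine oxidative ring contraction of flavanones and chromanones in acidic orthoformate to methyl 2,3-dihydrobenzofuran-3-carboxylates, a semipinacol-type 1,2-aryl shift. The O1–C2–C3–C3a–C7a ring is closed by contraction of the pyranone (C3–C3a made, C4–C4a broken) and not by an end-to-end cyclisation, so no Baldwin mode applies. The new C3 stereocentre is controlled by the existing C2 centre: anti attack of iodine followed by migration with inversion at C3 places the ester trans to the aryl group, which is also the more stable arrangement, and C2 itself is not touched. The step needs ring-A migration to win over the shift of ring B from C2 to C3 (isoflavone) and over elimination (flavone); the electron-poor tosyloxy ring B, the activation of C4a by the ring oxygen and the non-basic medium (no enolate, so no retro-oxa-Michael opening at C2) should secure this, while bromine blocks the position para to the ring oxygen against oxidation.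

Step 7
Reactants: 11 methyl (2S,3S)-5-bromo-7-methoxy-2-[3-methoxy-4-(tosyloxy)phenyl]-2,3-dihydrobenzofuran-3-carboxylate
Product: 12 [(2S,3R)-5-bromo-7-methoxy-2-[3-methoxy-4-(tosyloxy)phenyl]-2,3-dihydrobenzofuran-3-yl]methanol
Conditions: i-Bu2AlH (2.5 equiv), CH2Cl2, −78 to 0 °C; aq. potassium sodium tartrate
Reagents that add atoms: none
Why: Ester reduction by a Lewis-acidic hydride at low temperature; no base is present, so C3 is not epimerised and no β-elimination of the ring oxygen occurs, and the aryl bromide and aryl sulfonate should survive (the C3 descriptor changes to R only through the priority rules).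

Step 8
Reactants: 12 [(2S,3R)-5-bromo-7-methoxy-2-[3-methoxy-4-(tosyloxy)phenyl]-2,3-dihydrobenzofuran-3-yl]methanol; 13 eugenol (4-allyl-2-methoxyphenol)
Product: 14 (2S,3R)-3-[(4-allyl-2-methoxyphenoxy)methyl]-5-bromo-7-methoxy-2-[3-methoxy-4-(tosyloxy)phenyl]-2,3-dihydrobenzofuran
Conditions: PPh3, diisopropyl azodicarboxylate, THF, 0 °C to rt
Reagents that add atoms: none
Why: Mitsunobu etherification; the primary alcohol is activated as its alkoxyphosphonium ion and displaced at C9 by the phenoxide of eugenol (a sufficiently acidic pronucleophile), with no stereocentre involved.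

Step 9
Reactants: 14 (2S,3R)-3-[(4-allyl-2-methoxyphenoxy)methyl]-5-bromo-7-methoxy-2-[3-methoxy-4-(tosyloxy)phenyl]-2,3-dihydrobenzofuran
Product: 15 (2S,3R)-5-allyl-3-[(4-allyl-2-methoxyphenoxy)methyl]-7-methoxy-2-[3-methoxy-4-(tosyloxy)phenyl]-2,3-dihydrobenzofuran
Conditions: allylSnBu3 (1.5 equiv), Pd(PPh3)4 (5 mol%), degassed toluene, 100 °C
Reagents that add atoms: allyltributylstannane, C=CC[Sn](CCCC)(CCCC)CCCC
Why: Stille allylation; zerovalent palladium bearing triphenylphosphine inserts into the aryl C–Br bond but not into the aryl tosylate, and the neutral conditions should leave both stereocentres and the terminal alkenes unchanged.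

Step 10
Reactants: 15 (2S,3R)-5-allyl-3-[(4-allyl-2-methoxyphenoxy)methyl]-7-methoxy-2-[3-methoxy-4-(tosyloxy)phenyl]-2,3-dihydrobenzofuran
Product: 16 4-[(2S,3R)-5-allyl-3-[(4-allyl-2-methoxyphenoxy)methyl]-7-methoxy-2,3-dihydrobenzofuran-2-yl]-2-methoxyphenol (CNP0138854.1)
Conditions: KOH (10 equiv), MeOH/THF/H2O, 60 °C; then aq. HCl to pH 5
Reagents that add atoms: none
Why: Alkaline cleavage of an aryl sulfonate by hydroxide attack at sulfur; neither stereocentre is acidic and allylarenes should not isomerise to propenylarenes under aqueous-alcoholic KOH at this temperature.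

**Compound list**
1 | 2-hydroxy-3-methoxyacetophenone | CC(=O)c1cccc(OC)c1O | starting material
2 | 1-(5-bromo-2-hydroxy-3-methoxyphenyl)ethanone | CC(=O)c1cc(Br)cc(OC)c1O | intermediate
3 | (E)-1-(5-bromo-2-hydroxy-3-methoxyphenyl)-3-(dimethylamino)prop-2-en-1-one | CN(C)/C=C/C(=O)c1cc(Br)cc(OC)c1O | intermediate (not isolated)
4 | 6-bromo-8-methoxy-4H-chromen-4-one | COc1cc(Br)cc2c(=O)ccoc12 | intermediate
5 | 2-methoxy-4-(4,4,5,5-tetramethyl-1,3,2-dioxaborolan-2-yl)phenol | COc1cc(B2OC(C)(C)C(C)(C)O2)ccc1O | starting material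
6 | 2-methoxy-4-(4,4,5,5-tetramethyl-1,3,2-dioxaborolan-2-yl)phenyl 4-methylbenzenesulfonate | COc1cc(B2OC(C)(C)C(C)(C)O2)ccc1OS(=O)(=O)c1ccc(C)cc1 | intermediate
7 | [3-methoxy-4-(tosyloxy)phenyl]boronic acid | COc1cc(B(O)O)ccc1OS(=O)(=O)c1ccc(C)cc1 | intermediate
8 | (S)-6-bromo-8-methoxy-2-[3-methoxy-4-(tosyloxy)phenyl]chroman-4-one | COc1cc(Br)cc2C(=O)C[C@@H](c3ccc(OS(=O)(=O)c4ccc(C)cc4)c(OC)c3)Oc12 | intermediate
9 | (2S)-6-bromo-4,8-dimethoxy-2-[3-methoxy-4-(tosyloxy)phenyl]-2H-chromene | COc1cc(Br)cc2C(OC)=C[C@@H](c3ccc(OS(=O)(=O)c4ccc(C)cc4)c(OC)c3)Oc12 | intermediate (not isolated)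
10 | trans-3-[acetoxy(phenyl)iodanyl]-6-bromo-4,4,8-trimethoxy-2-[3-methoxy-4-(tosyloxy)phenyl]chromane, C2 configured as in 8 | COc1cc(Br)cc2c1O[C@H](c1ccc(OS(=O)(=O)c3ccc(C)cc3)c(OC)c1)[C@@H](I(OC(C)=O)c1ccccc1)C2(OC)OC | intermediate (not isolated)
11 | methyl (2S,3S)-5-bromo-7-methoxy-2-[3-methoxy-4-(tosyloxy)phenyl]-2,3-dihydrobenzofuran-3-carboxylate (trans) | COC(=O)[C@H]2c3cc(Br)cc(OC)c3O[C@@H]2c2ccc(OS(=O)(=O)c4ccc(C)cc4)c(OC)c2 | intermediate
12 | [(2S,3R)-5-bromo-7-methoxy-2-[3-methoxy-4-(tosyloxy)phenyl]-2,3-dihydrobenzofuran-3-yl]methanol | OC[C@H]2c3cc(Br)cc(OC)c3O[C@@H]2c2ccc(OS(=O)(=O)c4ccc(C)cc4)c(OC)c2 | intermediate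
13 | eugenol (4-allyl-2-methoxyphenol) | C=CCc1ccc(O)c(OC)c1 | starting material
14 | (2S,3R)-3-[(4-allyl-2-methoxyphenoxy)methyl]-5-bromo-7-methoxy-2-[3-methoxy-4-(tosyloxy)phenyl]-2,3-dihydrobenzofuran | C=CCc1ccc(OC[C@H]2c3cc(Br)cc(OC)c3O[C@@H]2c2ccc(OS(=O)(=O)c4ccc(C)cc4)c(OC)c2)c(OC)c1 | intermediate
15 | (2S,3R)-5-allyl-3-[(4-allyl-2-methoxyphenoxy)methyl]-7-methoxy-2-[3-methoxy-4-(tosyloxy)phenyl]-2,3-dihydrobenzofuran | C=CCc1ccc(OC[C@H]2c3cc(CC=C)cc(OC)c3O[C@@H]2c2ccc(OS(=O)(=O)c4ccc(C)cc4)c(OC)c2)c(OC)c1 | intermediate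
16 | 4-[(2S,3R)-5-allyl-3-[(4-allyl-2-methoxyphenoxy)methyl]-7-methoxy-2,3-dihydrobenzofuran-2-yl]-2-methoxyphenol | C=CCc1ccc(OC[C@H]2c3cc(CC=C)cc(OC)c3O[C@@H]2c2ccc(O)c(OC)c2)c(OC)c1 | target

**Step count and risk**

Total steps: 10. Longest linear sequence: 8 steps (steps 1, 2, 5, 6, 7, 8, 9, 10).

Steps most likely to fail:

1. Step 6 (ring contraction). The wrong group may migrate (ring B from C2 to C3, leading to an isoflavone), the iodanyl intermediate may eliminate to the flavone, or C2 may partly lose its configuration through acid-mediated opening of the benzylic ether. Fallback, from 8 back to 11: the same C4a shift is driven by a carbene instead of an iodane. Flavanone 8 is condensed with Me2NCH(OMe)2 (toluene, 90 °C) to the 3-(dimethylaminomethylene)flavanone F1. Diazo transfer with TsN3 (MeCN, rt) gives the 3-diazoflavanone F2. Photolysis (365 nm, MeOH) triggers a Wolff rearrangement in which C4a migrates to C3, and methanol traps the ring-contracted ketene as the ester. Any cis ester F3 formed on protonation is equilibrated with catalytic NaOMe in MeOH at 0 °C to the trans ester 11.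

2. Step 5 (asymmetric arylation). Facial selectivity may be poor on the 8-methoxychromone, or insertion may be slow enough that protodeboronation consumes the aryl donor. Fallback, from 2 back to 8: the flavanone is made racemic and resolved. Vanillin is tosylated (TsCl, Et3N, CH2Cl2) to 4-formyl-2-methoxyphenyl tosylate F4. Claisen–Schmidt condensation of 2 with it (KOH, EtOH, rt) gives the 2'-hydroxychalcone F5, and NaOAc in refluxing EtOH closes this by oxa-Michael addition to the racemic flavanone F6. Asymmetric transfer hydrogenation with RuCl[(R,R)-TsDPEN](p-cymene) and HCO2H/Et3N is then run to about half conversion as a kinetic resolution. The (R)-enantiomer should be reduced faster to the cis-(2R,4R)-flavan-4-ol F7, which is separated by chromatography from the remaining (S)-flavanone 8.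

3. Step 8 (Mitsunobu etherification). Substitution at the β-branched primary carbon may be slow, so that the alkoxyphosphonium ion is consumed by the hydrazide or loses the benzylic C3 proton by β-elimination. Fallback, from 12 back to 14: the alcohol is first converted (MsCl, Et3N, CH2Cl2, 0 °C) to the mesylate F8, which is then displaced by the cesium phenoxide of eugenol 13 (Cs2CO3, DMF, 50 °C) in a Williamson etherification to give 14.

**Further compounds**
F1 | step 6 | 6-bromo-3-[(dimethylamino)methylidene]-8-methoxy-2-[3-methoxy-4-(tosyloxy)phenyl]chroman-4-one, C2 configured as in 8 | COc1cc(Br)cc2C(=O)C(=CN(C)C)[C@@H](c3ccc(OS(=O)(=O)c4ccc(C)cc4)c(OC)c3)Oc12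
F2 | step 6 | 6-bromo-3-diazo-8-methoxy-2-[3-methoxy-4-(tosyloxy)phenyl]chroman-4-one, C2 configured as in 8 | COc1cc(Br)cc2C(=O)C(=[N+]=[N-])[C@@H](c3ccc(OS(=O)(=O)c4ccc(C)cc4)c(OC)c3)Oc12
F3 | step 6 | methyl (2S,3R)-5-bromo-7-methoxy-2-[3-methoxy-4-(tosyloxy)phenyl]-2,3-dihydrobenzofuran-3-carboxylate (cis) | COC(=O)[C@@H]2c3cc(Br)cc(OC)c3O[C@@H]2c2ccc(OS(=O)(=O)c4ccc(C)cc4)c(OC)c2
F4 | step 5 | 4-formyl-2-methoxyphenyl 4-methylbenzenesulfonate | COc1cc(C=O)ccc1OS(=O)(=O)c1ccc(C)cc1
F5 | step 5 | (E)-1-(5-bromo-2-hydroxy-3-methoxyphenyl)-3-[3-methoxy-4-(tosyloxy)phenyl]prop-2-en-1-one | COc1cc(Br)cc(C(=O)/C=C/c2ccc(OS(=O)(=O)c3ccc(C)cc3)c(OC)c2)c1O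
F6 | step 5 | racemic 6-bromo-8-methoxy-2-[3-methoxy-4-(tosyloxy)phenyl]chroman-4-one | COc1cc(Br)cc2C(=O)CC(c3ccc(OS(=O)(=O)c4ccc(C)cc4)c(OC)c3)Oc12
F7 | step 5 | (2R,4R)-6-bromo-8-methoxy-2-[3-methoxy-4-(tosyloxy)phenyl]chroman-4-ol (cis) | COc1cc(Br)cc2[C@H](O)C[C@H](c3ccc(OS(=O)(=O)c4ccc(C)cc4)c(OC)c3)Oc12
F8 | step 8 | [(2S,3R)-5-bromo-7-methoxy-2-[3-methoxy-4-(tosyloxy)phenyl]-2,3-dihydrobenzofuran-3-yl]methyl methanesulfonate | CS(=O)(=O)OC[C@H]2c3cc(Br)cc(OC)c3O[C@@H]2c2ccc(OS(=O)(=O)c4ccc(C)cc4)c(OC)c2
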